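**Retrosynthetic overview**

1. Feature: in the bicyclic core the oxolane ring (O5, C4 bearing the aryl group, C3a, C6a, C6) holds the lactone carbonyl carbon C1 as an exocyclic carbon on C6a, the ring carbon next to the O-bound methylene C6. This is what is left of a 2-aryl-oxan-4-one once its carbonyl carbon is pushed out of the ring.
2. Target 26 ⇐ methyl all-cis oxolane-3-carboxylate 24 (desilylation, lactone closed last) ⇐ 5-diazo-oxan-4-one 22 by photochemical Wolff ring contraction (oxane → oxolane; old C3–C5 bond made, old C4 becomes the ester carbon).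
3. 22 ⇐ cis-2-aryl-3-(silyloxymethyl)-2,3-dihydropyran-4-one 19 (conjugate reduction with in-flask trifluoroacetylation of the enolate, then deacylative diazo transfer) ⇐ endo hetero-Diels–Alder reaction of aldehyde 12 with diene 17.
4. 12 ⇐ aryl bromide 10 (Br/Li exchange, DMF) ⇐ anti glycolate aldol of aryloxyacetyl thioimide 4 with silylated vanillin 6, which sets both side-chain centres.
5. Ring order: pyranone ring (step 12), contracted to the oxolane (step 15), γ-lactone (step 16).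

Key step: step 15

Assumption: the TiCl4-promoted aldol of step 4 is taken to occur on the thiocarbonyl-chelated enolate face (α-sense opposite to the boron syn aldol of the same auxiliary series), and the (1R,2S)-ligand of step 12 to expose the Re face of the formyl group; if either sense proves reversed, the antipodal auxiliary or ligand is used and nothing else changes.

Abbreviations: TBS = tert-butyldimethylsilyl; TES = triethylsilyl; Ar = 4-{[(1R,2S)-1,3-bis(TBS-oxy)-1-(3-methoxy-4-TBS-oxyphenyl)propan-2-yl]oxy}-3,5-dimethoxyphenyl.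

**Route**

Step 1
Reactants: 1 4-bromo-2,6-dimethoxyphenol
Product: 2 2-(4-bromo-2,6-dimethoxyphenoxy)acetic acid
Conditions: NaH (2.2 equiv), BrCH2CO2H, THF, 0 °C → reflux; aq HCl
Reagents that add atoms: bromoacetic acid, OC(=O)CBr
Why: Williamson-type O-alkylation of the sodium phenoxide by sodium bromoacetate; the 2,6-dimethoxyphenoxide remains a competent SN2 nucleophile toward a primary α-halo carboxylate.

Step 2
Reactants: 2 2-(4-bromo-2,6-dimethoxyphenoxy)acetic acid; 3 (S)-4-benzyl-1,3-oxazolidine-2-thione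
Product: 4 (S)-4-benzyl-3-[2-(4-bromo-2,6-dimethoxyphenoxy)acetyl]-1,3-oxazolidine-2-thione
Conditions: DCC, DMAP (cat.), CH2Cl2, 0 °C → rt
Reagents that add atoms: none
Why: Carbodiimide/DMAP N-acylation, the usual way to make N-glycolyl oxazolidinethiones; no stereocentre is touched.

Step 3
Reactants: 5 vanillin
Product: 6 4-(TBS-oxy)-3-methoxybenzaldehyde
Conditions: TBSCl, imidazole, DMF, rt
Reagents that add atoms: tert-butyldimethylsilyl chloride, CC(C)(C)[Si](C)(C)Cl
Why: Imidazole-promoted silylation masks the acidic phenol before the titanium aldol.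

Step 4
Reactants: 4 (S)-4-benzyl-3-[2-(4-bromo-2,6-dimethoxyphenoxy)acetyl]-1,3-oxazolidine-2-thione; 6 4-(TBS-oxy)-3-methoxybenzaldehyde
Product: 8 (S)-4-benzyl-3-[(2R,3R)-2-(4-bromo-2,6-dimethoxyphenoxy)-3-hydroxy-3-(3-methoxy-4-TBS-oxyphenyl)propanoyl]-1,3-oxazolidine-2-thione, via trichlorotitanium Z-enolate 7 (not isolated)
Conditions: TiCl4 (1.05 equiv), i-Pr2NEt (1.1 equiv), CH2Cl2, −78 °C; then 6 (2.5 equiv) premixed with TiCl4 (2.5 equiv), −78 °C; aq NH4Cl
Reagents that add atoms: none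
Why: Titanium-mediated anti-selective glycolate aldol: the titanium of (Z)-enolate 7, held by the thiocarbonyl and the α-aryloxy oxygen, cannot bind an aldehyde already complexed to TiCl4, so addition should go through an open transition state on the enolate face away from the benzyl group and set C2 (R) and C3 (R) in an anti relation.

Step 5
Reactants: 8 anti aldol adduct
Product: 9 (1R,2S)-2-(4-bromo-2,6-dimethoxyphenoxy)-1-(3-methoxy-4-TBS-oxyphenyl)propane-1,3-diol
Conditions: LiBH4, MeOH (1.1 equiv), THF, 0 °C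
Reagents that add atoms: none
Why: Borohydride reduction of the activated N-acyl thioimide should give the primary alcohol and return the auxiliary without touching either stereocentre.

Step 6
Reactants: 9 (1R,2S)-diol
Product: 10 5-bromo-2-{[(1R,2S)-1,3-bis(TBS-oxy)-1-(3-methoxy-4-TBS-oxyphenyl)propan-2-yl]oxy}-1,3-dimethoxybenzene
Conditions: TBSOTf (2.5 equiv), 2,6-lutidine, CH2Cl2, 0 °C
Reagents that add atoms: tert-butyldimethylsilyl trifluoromethanesulfonate, CC(C)(C)[Si](C)(C)OS(=O)(=O)C(F)(F)F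
Why: A silyl triflate with a hindered pyridine base silylates the primary and the hindered benzylic secondary hydroxyl alike.

Step 7
Reactants: 10 tris-silylated aryl bromide
Product: 12 4-{[(1R,2S)-1,3-bis(TBS-oxy)-1-(3-methoxy-4-TBS-oxyphenyl)propan-2-yl]oxy}-3,5-dimethoxybenzaldehyde (Ar–CHO), via aryllithium 11 (not isolated)
Conditions: n-BuLi, THF, −78 °C; DMF, −78 → 0 °C; aq NH4Cl
Reagents that add atoms: N,N-dimethylformamide, CN(C)C=O
Why: Bromine–lithium exchange outruns any deprotonation at −78 °C and the aryllithium is formylated by DMF (Bouveault-type formylation); aryl and alkyl silyl ethers are inert here.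

Step 8
Reactants: 13 3-(TBS-oxy)propanal
Product: 14 rac-5-(TBS-oxy)pent-1-yn-3-ol
Conditions: HC≡CMgBr, THF, 0 °C; aq NH4Cl
Reagents that add atoms: ethynylmagnesium bromide, C#C[Mg]Br
Why: 1,2-Addition of an alkynyl Grignard reagent to an aldehyde; the carbinol centre is racemic and is removed in step 9.

Step 9
Reactants: 14 rac-5-(TBS-oxy)pent-1-yn-3-ol
Product: 15 5-(TBS-oxy)pent-1-yn-3-one
Conditions: MnO2, CH2Cl2, rt
Reagents that add atoms: none
Why: MnO2 oxidises the activated propargylic alcohol selectively and leaves the silyl ether alone.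

Step 10
Reactants: 15 5-(TBS-oxy)pent-1-yn-3-one
Product: 16 (E)-5-(TBS-oxy)-1-methoxypent-1-en-3-one
Conditions: MeOH, DABCO (10 mol%), CH2Cl2, 0 °C → rt
Reagents that add atoms: methanol, CO
Why: Amine-catalysed oxa-Michael addition of methanol to the terminal ynone should give the thermodynamically preferred (E)-β-methoxy enone.

Step 11
Reactants: 16 (E)-5-(TBS-oxy)-1-methoxypent-1-en-3-one
Product: 17 (1E,3Z)-5-(TBS-oxy)-1-methoxy-3-(TES-oxy)penta-1,3-diene
Conditions: TESOTf, Et3N, Et2O, −78 → 0 °C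
Reagents that add atoms: triethylsilyl trifluoromethanesulfonate, CC[Si](CC)(CC)OS(=O)(=O)C(F)(F)F
Why: Soft enolisation of the vinylogous ester at its only α-methylene gives the 2-silyloxy diene with the (Z)-enol ether geometry (OSi cis to CH2OTBS) normal for such ketones.

Step 12
Reactants: 12 Ar–CHO; 17 (1E,3Z)-diene
Product: 19 (2R,3R)-2-Ar-3-[(TBS-oxy)methyl]-2,3-dihydro-4H-pyran-4-one, via methoxy-acetal cycloadduct 18 (not isolated)
Conditions: [CrCl(L)] (10 mol%; L = dianion of (1R,2S)-1-{[3-(1-adamantyl)-2-hydroxy-5-methylbenzylidene]amino}indan-2-ol), 4 Å MS, t-BuOMe, rt; then TFA, CH2Cl2, 0 °C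
Reagents that add atoms: none
Why: Lewis-acid-catalysed hetero-Diels–Alder reaction of an aldehyde with a 1-methoxy-3-silyloxy diene: the endo transition state puts aryl, CH2OTBS and OMe cis (C2/C3 cis from the Z enol ether), the chiral chromium complex should select the Re face of the formyl carbon to give 2R,3R irrespective of the remote side-chain centres, and acid then unveils the enone by loss of methanol and the silyl group.

Step 13
Reactants: 19 (2R,3R)-dihydropyranone
Product: 21 (2R,3R)-2-Ar-3-[(TBS-oxy)methyl]-5-(trifluoroacetyl)oxan-4-one (enol form), via lithium enolate 20 (not isolated)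
Conditions: LiBH(s-Bu)3 (1.05 equiv), THF, −78 °C; then CF3CO2CH2CF3 (1.5 equiv), −78 °C; 5% aq HCl work-up
Reagents that add atoms: 2,2,2-trifluoroethyl trifluoroacetate, O=C(OCC(F)(F)F)C(F)(F)F
Why: The hindered borohydride adds hydride 1,4 to the vinylogous ester and leaves the C4–C5 lithium enolate 20 as the only enolate regioisomer, which is C-acylated in the same flask by the activated trifluoroacetate (conjugate reduction followed by Claisen-type trapping of the enolate); no base ever meets the C3–H, so the acyl group can sit only at C5 and the cis relation is kept.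

Step 14
Reactants: 21 α-trifluoroacetyl ketone
Product: 22 (2R,3R)-2-Ar-5-diazo-3-[(TBS-oxy)methyl]oxan-4-one
Conditions: MsN3, Et3N, H2O (1 equiv), MeCN, rt
Reagents that add atoms: methanesulfonyl azide, CS(=O)(=O)N=[N+]=[N-]
Why: Deacylative Regitz diazo transfer: the 1,3-dicarbonyl anion attacks the sulfonyl azide and the trifluoroacetyl group leaves on the sulfonamide nitrogen, so the diazo group can sit only at C5.

Step 15
Reactants: 22 (2R,3R)-5-diazo-oxan-4-one
Product: 24 methyl (3R,4R,5R)-5-Ar-4-[(TBS-oxy)methyl]oxolane-3-carboxylate, via ketene 23 (not isolated)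
Conditions: hν (medium-pressure Hg lamp, Pyrex), degassed MeOH–THF, 0 °C
Reagents that add atoms: methanol, CO
Why: Excitation of the s-Z-locked cyclic α-diazo ketone expels N2 while old C3 (the ring carbon bearing CH2OTBS) shifts from the carbonyl carbon C4 to the diazo carbon C5, making the C3–C5 bond and ketene 23, whose C=C=O carbon (old C4) is now exocyclic and is captured by methanol. This is the photochemical Wolff ring contraction of a cyclic 2-diazo ketone with alcohol capture. The oxolane (old O1, C2, C3, C5, C6) is closed by this 1,2-shift, a six-to-five ring contraction, not by an end-to-end cyclisation. Old C3 migrates with retention, so the cis aryl/CH2OTBS relation from step 12 is carried through; the new ester-bearing centre should be set by protonation of the ester enol on the face away from the two cis substituents, placing CO2Me cis to them (3R). Only old C3 can migrate, so the regiochemistry is fixed by the position of the diazo group, and the concerted pathway favoured by the s-Z geometry should suppress 1,2-hydrogen shift from C6 and O–H insertion. A wrong ester epimer would not be fatal, because only the cis ester lactonises in step 16 and the trans ester can equilibrate at its α-carbon.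

Step 16
Reactants: 24 methyl (3R,4R,5R)-oxolane-3-carboxylate
Product: 26 CNP0398772.1, (3aR,4R,6aR)-4-(4-{[(1R,2S)-1,3-dihydroxy-1-(4-hydroxy-3-methoxyphenyl)propan-2-yl]oxy}-3,5-dimethoxyphenyl)tetrahydro-1H,3H-furo[3,4-c]furan-1-one, via tetraol methyl ester 25 (not isolated)
Conditions: Bu4NF, AcOH, THF, 0 °C → rt; then PPTS (cat.), CH2Cl2, rt
Reagents that add atoms: none
Why: Buffered fluoride cleaves the four Si–O bonds and the freed hydroxymethyl group acylates the neighbouring cis ester (5-exo-trig lactonisation, cis ring fusion the only one possible); no stereocentre is changed.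

**Compound list**

1 | 4-bromo-2,6-dimethoxyphenol | COc1cc(Br)cc(OC)c1O | starting material
2 | 2-(4-bromo-2,6-dimethoxyphenoxy)acetic acid | COc1cc(Br)cc(OC)c1OCC(=O)O | intermediate
3 | (S)-4-benzyl-1,3-oxazolidine-2-thione | S=C1OC[C@H](Cc2ccccc2)N1 | starting material
4 | (S)-4-benzyl-3-[2-(4-bromo-2,6-dimethoxyphenoxy)acetyl]-1,3-oxazolidine-2-thione | COc1cc(Br)cc(OC)c1OCC(=O)N1C(=S)OC[C@@H]1Cc1ccccc1 | intermediate
5 | vanillin | COc1cc(C=O)ccc1O | starting material
6 | 4-(TBS-oxy)-3-methoxybenzaldehyde | COc1cc(C=O)ccc1O[Si](C)(C)C(C)(C)C | intermediate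
7 | trichlorotitanium (Z)-enolate of 4 (not isolated) | COc1cc(Br)cc(OC)c1O/C=C(\O[Ti](Cl)(Cl)Cl)N1C(=S)OC[C@@H]1Cc1ccccc1 | intermediate
8 | (S)-4-benzyl-3-[(2R,3R)-2-(4-bromo-2,6-dimethoxyphenoxy)-3-hydroxy-3-(3-methoxy-4-TBS-oxyphenyl)propanoyl]-1,3-oxazolidine-2-thione | COc1cc([C@@H](O)[C@H](C(=O)N2C(=S)OC[C@@H]2Cc2ccccc2)Oc2c(OC)cc(Br)cc2OC)ccc1O[Si](C)(C)C(C)(C)C | intermediate
9 | (1R,2S)-2-(4-bromo-2,6-dimethoxyphenoxy)-1-(3-methoxy-4-TBS-oxyphenyl)propane-1,3-diol | COc1cc([C@@H](O)[C@H](CO)Oc2c(OC)cc(Br)cc2OC)ccc1O[Si](C)(C)C(C)(C)C | intermediate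
10 | 5-bromo-2-{[(1R,2S)-1,3-bis(TBS-oxy)-1-(3-methoxy-4-TBS-oxyphenyl)propan-2-yl]oxy}-1,3-dimethoxybenzene (Ar–Br) | COc1cc([C@@H](O[Si](C)(C)C(C)(C)C)[C@H](CO[Si](C)(C)C(C)(C)C)Oc2c(OC)cc(Br)cc2OC)ccc1O[Si](C)(C)C(C)(C)C | intermediate
11 | aryllithium Ar–Li (not isolated) | COc1cc([C@@H](O[Si](C)(C)C(C)(C)C)[C@H](CO[Si](C)(C)C(C)(C)C)Oc2c(OC)cc([Li])cc2OC)ccc1O[Si](C)(C)C(C)(C)C | intermediate
12 | Ar–CHO, 4-{[(1R,2S)-1,3-bis(TBS-oxy)-1-(3-methoxy-4-TBS-oxyphenyl)propan-2-yl]oxy}-3,5-dimethoxybenzaldehyde | COc1cc([C@@H](O[Si](C)(C)C(C)(C)C)[C@H](CO[Si](C)(C)C(C)(C)C)Oc2c(OC)cc(C=O)cc2OC)ccc1O[Si](C)(C)C(C)(C)C | intermediate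
13 | 3-(TBS-oxy)propanal | CC(C)(C)[Si](C)(C)OCCC=O | starting material
14 | rac-5-(TBS-oxy)pent-1-yn-3-ol | C#CC(O)CCO[Si](C)(C)C(C)(C)C | intermediate
15 | 5-(TBS-oxy)pent-1-yn-3-one | C#CC(=O)CCO[Si](C)(C)C(C)(C)C | intermediate
16 | (E)-5-(TBS-oxy)-1-methoxypent-1-en-3-one | CO/C=C/C(=O)CCO[Si](C)(C)C(C)(C)C | intermediate
17 | (1E,3Z)-5-(TBS-oxy)-1-methoxy-3-(TES-oxy)penta-1,3-diene | CO/C=C/C(O[Si](CC)(CC)CC)=C/CO[Si](C)(C)C(C)(C)C | intermediate
18 | (2R,3R,6S)-2-Ar-3-[(TBS-oxy)methyl]-6-methoxy-4-(TES-oxy)-3,6-dihydro-2H-pyran, all-cis (not isolated) | COc1cc([C@@H](O[Si](C)(C)C(C)(C)C)[C@H](CO[Si](C)(C)C(C)(C)C)Oc2c(OC)cc([C@@H]3O[C@H](OC)C=C(O[Si](CC)(CC)CC)[C@@H]3CO[Si](C)(C)C(C)(C)C)cc2OC)ccc1O[Si](C)(C)C(C)(C)C | intermediate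
19 | (2R,3R)-2-Ar-3-[(TBS-oxy)methyl]-2,3-dihydro-4H-pyran-4-one | COc1cc([C@@H](O[Si](C)(C)C(C)(C)C)[C@H](CO[Si](C)(C)C(C)(C)C)Oc2c(OC)cc([C@@H]3OC=CC(=O)[C@@H]3CO[Si](C)(C)C(C)(C)C)cc2OC)ccc1O[Si](C)(C)C(C)(C)C | intermediate
20 | lithium C4–C5 enolate of (2R,3R)-2-Ar-3-[(TBS-oxy)methyl]oxan-4-one (not isolated) | COc1cc([C@@H](O[Si](C)(C)C(C)(C)C)[C@H](CO[Si](C)(C)C(C)(C)C)Oc2c(OC)cc([C@@H]3OCC=C(O[Li])[C@@H]3CO[Si](C)(C)C(C)(C)C)cc2OC)ccc1O[Si](C)(C)C(C)(C)C | intermediate
21 | (2R,3R)-2-Ar-3-[(TBS-oxy)methyl]-5-(trifluoroacetyl)oxan-4-one, drawn as its enol | COc1cc([C@@H](O[Si](C)(C)C(C)(C)C)[C@H](CO[Si](C)(C)C(C)(C)C)Oc2c(OC)cc([C@@H]3OCC(C(=O)C(F)(F)F)=C(O)[C@@H]3CO[Si](C)(C)C(C)(C)C)cc2OC)ccc1O[Si](C)(C)C(C)(C)C | intermediate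
22 | (2R,3R)-2-Ar-5-diazo-3-[(TBS-oxy)methyl]oxan-4-one | COc1cc([C@@H](O[Si](C)(C)C(C)(C)C)[C@H](CO[Si](C)(C)C(C)(C)C)Oc2c(OC)cc([C@@H]3OCC(=[N+]=[N-])C(=O)[C@@H]3CO[Si](C)(C)C(C)(C)C)cc2OC)ccc1O[Si](C)(C)C(C)(C)C | intermediate
23 | ketene, (4R,5R)-5-Ar-4-[(TBS-oxy)methyl]oxolan-3-ylidene-methanone (not isolated) | COc1cc([C@@H](O[Si](C)(C)C(C)(C)C)[C@H](CO[Si](C)(C)C(C)(C)C)Oc2c(OC)cc([C@@H]3OCC(=C=O)[C@@H]3CO[Si](C)(C)C(C)(C)C)cc2OC)ccc1O[Si](C)(C)C(C)(C)C | intermediate
24 | methyl (3R,4R,5R)-5-Ar-4-[(TBS-oxy)methyl]oxolane-3-carboxylate, all-cis | COc1cc([C@@H](O[Si](C)(C)C(C)(C)C)[C@H](CO[Si](C)(C)C(C)(C)C)Oc2c(OC)cc([C@@H]3OC[C@H](C(=O)OC)[C@@H]3CO[Si](C)(C)C(C)(C)C)cc2OC)ccc1O[Si](C)(C)C(C)(C)C | intermediate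
25 | methyl (3R,4R,5R)-5-(4-{[(1R,2S)-1,3-dihydroxy-1-(4-hydroxy-3-methoxyphenyl)propan-2-yl]oxy}-3,5-dimethoxyphenyl)-4-(hydroxymethyl)oxolane-3-carboxylate (not isolated) | COc1cc([C@@H](O)[C@H](CO)Oc2c(OC)cc([C@@H]3OC[C@H](C(=O)OC)[C@@H]3CO)cc2OC)ccc1O | intermediate
26 | CNP0398772.1, (3aR,4R,6aR)-4-(4-{[(1R,2S)-1,3-dihydroxy-1-(4-hydroxy-3-methoxyphenyl)propan-2-yl]oxy}-3,5-dimethoxyphenyl)tetrahydro-1H,3H-furo[3,4-c]furan-1-one | COc1cc([C@@H](O)[C@H](CO)Oc2c(OC)cc([C@@H]3OC[C@@H]4C(=O)OC[C@@H]43)cc2OC)ccc1O | target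

**Step count and risks**

Total steps: 16. Longest linear sequence: 11 steps (steps 1, 2, 4, 5, 6, 7, 12, 13, 14, 15, 16, from phenol 1 to target 26).

Steps most likely to fail:

Step 4. With an O-aryl glycolate and an aromatic aldehyde the open-transition-state aldol may give a poor anti/syn ratio or use the other enolate face. The fallback sets out from acid 2 and aldehyde 6 and uses a boron syn aldol of established sense followed by inversion of the benzylic carbinol. Acid 2 is attached (pivaloyl mixed anhydride, lithiated auxiliary) to (R)-4-benzyl-1,3-oxazolidin-2-one to give (R)-4-benzyl-3-[2-(4-bromo-2,6-dimethoxyphenoxy)acetyl]-1,3-oxazolidin-2-one F1. Its dibutylboron (Z)-enolate (Bu2BOTf, i-Pr2NEt) adds to 6 through the closed chair transition state to give the (2R,3S) syn adduct F2. LiBH4 then gives the (1S,2S) threo diol F3, and TBSCl/imidazole silylates only the primary hydroxyl to give the mono-silyl ether F4. Periodinane oxidation (DMP, NaHCO3) gives the (S)-configured aryl ketone F5, and chelation-controlled reduction with Zn(BH4)2 should deliver the erythro (1R,2S) alcohol F6. Silylation of F6 with TBSOTf rejoins the route at bromide 10.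

Step 12. The electron-rich, bulky aryl aldehyde may react slowly, the reaction may leak into a stepwise Mukaiyama-aldol pathway that erodes the cis relation, or catalyst control of the aldehyde face may be weak. The fallback sets out from aldehyde 12 and enone 16 and replaces the cycloaddition by a reagent-controlled aldol and ring closure. Enone 16 is converted with (Ipc)2BOTf/i-Pr2NEt (the enantiomer that attacks the Re face of the aldehyde) into its (Z)-boron enolate and added to 12, giving the syn aldol (E,4R,5R)-5-Ar-5-hydroxy-1-methoxy-4-[(TBS-oxy)methyl]pent-1-en-3-one F7. Brief TFA treatment then closes F7 by oxa-Michael addition and loss of methanol; the syn aldol maps onto the cis ring, and the route is rejoined at dihydropyranone 19.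

Step 15. The excited diazo ketone may divert into 1,2-hydrogen shift from the O-bound methylene or O–H insertion into methanol instead of rearranging, or the ester enol may be protonated to the trans ester. The fallback sets out from diazo ketone 22 and lets the substrate capture its own ketene. The two primary silyl ethers of 22 are removed with PPTS in MeOH at rt to give the diol (2R,3R)-5-diazo-3-(hydroxymethyl)oxan-4-one F8 (benzylic and aryl silyl ethers retained). Irradiation of F8 in dilute CH2Cl2 without an external nucleophile allows the cis hydroxymethyl group to trap the ketene, giving the bicyclic lactone F9 directly; the ring fusion can only be cis, so the ester-centre question disappears. Bu4NF/AcOH then removes the two remaining silyl groups from F9 and the route ends at target 26.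

**Further compounds**

F1 | step 4 | (R)-4-benzyl-3-[2-(4-bromo-2,6-dimethoxyphenoxy)acetyl]-1,3-oxazolidin-2-one | COc1cc(Br)cc(OC)c1OCC(=O)N1C(=O)OC[C@H]1Cc1ccccc1
F2 | step 4 | (R)-4-benzyl-3-[(2R,3S)-2-(4-bromo-2,6-dimethoxyphenoxy)-3-hydroxy-3-(3-methoxy-4-TBS-oxyphenyl)propanoyl]-1,3-oxazolidin-2-one | COc1cc([C@H](O)[C@H](C(=O)N2C(=O)OC[C@H]2Cc2ccccc2)Oc2c(OC)cc(Br)cc2OC)ccc1O[Si](C)(C)C(C)(C)C
F3 | step 4 | (1S,2S)-2-(4-bromo-2,6-dimethoxyphenoxy)-1-(3-methoxy-4-TBS-oxyphenyl)propane-1,3-diol | COc1cc([C@H](O)[C@H](CO)Oc2c(OC)cc(Br)cc2OC)ccc1O[Si](C)(C)C(C)(C)C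
F4 | step 4 | (1S,2S)-2-(4-bromo-2,6-dimethoxyphenoxy)-3-(TBS-oxy)-1-(3-methoxy-4-TBS-oxyphenyl)propan-1-ol | COc1cc([C@H](O)[C@H](CO[Si](C)(C)C(C)(C)C)Oc2c(OC)cc(Br)cc2OC)ccc1O[Si](C)(C)C(C)(C)C
F5 | step 4 | (S)-2-(4-bromo-2,6-dimethoxyphenoxy)-3-(TBS-oxy)-1-(3-methoxy-4-TBS-oxyphenyl)propan-1-one | COc1cc(C(=O)[C@H](CO[Si](C)(C)C(C)(C)C)Oc2c(OC)cc(Br)cc2OC)ccc1O[Si](C)(C)C(C)(C)C
F6 | step 4 | (1R,2S)-2-(4-bromo-2,6-dimethoxyphenoxy)-3-(TBS-oxy)-1-(3-methoxy-4-TBS-oxyphenyl)propan-1-ol | COc1cc([C@@H](O)[C@H](CO[Si](C)(C)C(C)(C)C)Oc2c(OC)cc(Br)cc2OC)ccc1O[Si](C)(C)C(C)(C)C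
F7 | step 12 | (E,4R,5R)-5-Ar-5-hydroxy-1-methoxy-4-[(TBS-oxy)methyl]pent-1-en-3-one | COc1cc([C@@H](O[Si](C)(C)C(C)(C)C)[C@H](CO[Si](C)(C)C(C)(C)C)Oc2c(OC)cc([C@H](O)[C@@H](CO[Si](C)(C)C(C)(C)C)C(=O)/C=C/OC)cc2OC)ccc1O[Si](C)(C)C(C)(C)C
F8 | step 15 | (2R,3R)-5-diazo-3-(hydroxymethyl)-2-(4-{[(1R,2S)-3-hydroxy-1-(TBS-oxy)-1-(3-methoxy-4-TBS-oxyphenyl)propan-2-yl]oxy}-3,5-dimethoxyphenyl)oxan-4-one | COc1cc([C@@H](O[Si](C)(C)C(C)(C)C)[C@H](CO)Oc2c(OC)cc([C@@H]3OCC(=[N+]=[N-])C(=O)[C@@H]3CO)cc2OC)ccc1O[Si](C)(C)C(C)(C)C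
F9 | step 15 | (3aR,4R,6aR)-4-(4-{[(1R,2S)-3-hydroxy-1-(TBS-oxy)-1-(3-methoxy-4-TBS-oxyphenyl)propan-2-yl]oxy}-3,5-dimethoxyphenyl)tetrahydro-1H,3H-furo[3,4-c]furan-1-one | COc1cc([C@@H](O[Si](C)(C)C(C)(C)C)[C@H](CO)Oc2c(OC)cc([C@@H]3OC[C@@H]4C(=O)OC[C@@H]43)cc2OC)ccc1O[Si](C)(C)C(C)(C)C
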